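Cuts: the C2 and C5 hydroxyls go back to a methyl and an ethyl vinylogous ester, and the quinone to its hydroquinone. Ring bond C4–C5 is then cut, followed by C1–C6, C3–C1', and in the side chain C10'–C11' and C12'–C13'.
Enabling feature: in the single ring, C1(=O)–C2(OH)–C3(alkyl)–C4(=O) has the carbon and oxygen pattern of a squarate four-membered ring. C5(OH)–C6(H) has that of a 2-alkoxyvinyl group, so the quinone is a cyclobutenone enlarged by two carbons.
Forward: the C19 chain is made first (Johnson–Claisen forms C12'–C13', copper-catalysed coupling forms C10'–C11') and its Grignard reagent is joined to dimethyl squarate (C3–C1'). (Z)-2-Ethoxyvinyllithium then adds to the ketone-like carbonyl (C1–C6), and heating opens the four-membered ring and closes the six-membered ring at C4–C5.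
Silver oxide oxidation and hydroxide hydrolysis of both alkoxy groups then give the dihydroxyquinone.
Stereochemistry: the target has no stereocentre. Its E C14'=C15' alkene comes from the chair transition state of the Johnson–Claisen step and is not touched afterwards.

Key step: step 8

Remark: because the target is achiral, there is no enantiomer to select. Racemic hept-1-en-3-ol and a racemic cyclobutenone carbinol are therefore adequate, and only the E alkene has to be controlled.

Step 1
Reactants: 1 racemic hept-1-en-3-ol; 2 triethyl orthoacetate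
Product: 4 ethyl (E)-non-4-enoate, via mixed ketene acetal 3 (not isolated)
Conditions: EtCO2H (cat.), excess 2 as solvent, 140 °C, EtOH distilled off
Reagents that add atoms: none
Why: Johnson–Claisen orthoester rearrangement: acid-catalysed exchange and loss of ethanol give ketene acetal 3, whose [3,3] shift runs through a chair with the butyl group equatorial and should therefore set the E geometry of the new C4=C5 alkene, the carbinol stereocentre being consumed so that racemic 1 is sufficient.

Step 2
Reactants: 4 ethyl (E)-non-4-enoate
Product: 5 (E)-non-4-en-1-ol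
Conditions: LiAlH4, THF, 0 °C to rt; aqueous work-up
Reagents that add atoms: none
Why: Hydride reduction of an ester to the primary alcohol with LiAlH4, which does not touch an isolated alkene.

Step 3
Reactants: 5 (E)-non-4-en-1-ol
Product: 6 (E)-1-bromonon-4-ene
Conditions: CBr4, PPh3, CH2Cl2, 0 °C
Reagents that add atoms: carbon tetrabromide, BrC(Br)(Br)Br
Why: Appel bromination, an SN2 displacement of the oxyphosphonium ion under neutral conditions that should leave the position and geometry of the alkene unchanged.

Step 4
Reactants: 6 (E)-1-bromonon-4-ene; 7 10-bromodecan-1-ol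
Product: 10 (E)-nonadec-14-en-1-ol, via (E)-non-4-enylmagnesium bromide 8 (not isolated), via chloromagnesium 10-bromodecan-1-olate 9 (not isolated)
Conditions: 6, Mg, THF, 40 °C (gives 8); 7, MeMgCl (1.0 equiv), THF, 0 °C (gives 9); 8 added to 9, Li2CuCl4 (3 mol %), THF, −10 °C to rt; 1 M HCl
Reagents that add atoms: none
Why: Copper-catalysed sp3–sp3 cross-coupling of a primary alkyl Grignard reagent with a primary alkyl bromide (Kochi-type, Li2CuCl4), with the hydroxyl group masked in the flask as its magnesium alkoxide as is usual for ω-bromo alcohols, and with a pent-4-enyl-type Grignard reagent that has no tendency to cyclise.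

Step 5
Reactants: 10 (E)-nonadec-14-en-1-ol
Product: 11 (E)-19-bromononadec-5-ene, that is (E)-nonadec-14-enyl bromide
Conditions: CBr4, PPh3, CH2Cl2, 0 °C
Reagents that add atoms: carbon tetrabromide, BrC(Br)(Br)Br
Why: Appel bromination as in step 3, chosen because neither free bromine nor strong acid meets the alkene.

Step 6
Reactants: 11 (E)-19-bromononadec-5-ene; 12 dimethyl squarate
Product: 15 3-methoxy-4-[(E)-nonadec-14-enyl]cyclobut-3-ene-1,2-dione, via (E)-nonadec-14-enylmagnesium bromide 13 (not isolated), via squarate 1,2-adduct 14 (not isolated)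
Conditions: 11, Mg, THF, 45 °C; added to 12, THF, −78 °C; aq NH4Cl; crude 14, conc. HCl (cat.), CH2Cl2, rt
Reagents that add atoms: none
Why: 1,2-Addition of a Grignard reagent to a squarate ester stops at the mono-adduct because the remaining carbonyl is a vinylogous ester, and acid-catalysed allylic ionisation, rehydration and loss of methanol then give the 3-alkyl-4-alkoxycyclobutenedione, the standard entry to this class.

Step 7
Reactants: 15 3-methoxy-4-[(E)-nonadec-14-enyl]cyclobut-3-ene-1,2-dione; 16 (Z)-1-bromo-2-ethoxyethene
Product: 18 racemic 4-[(Z)-2-ethoxyvinyl]-4-hydroxy-3-methoxy-2-[(E)-nonadec-14-enyl]cyclobut-2-en-1-one, via (Z)-2-ethoxyvinyllithium 17 (not isolated)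
Conditions: 16, t-BuLi (2 equiv per 16), Et2O, −78 °C; 15 in THF, −78 °C; H2O quench at −78 °C, pH 7 buffer wash; short plug of Et3N-deactivated silica
Reagents that add atoms: none
Why: Bromine–lithium exchange with retention gives the internally coordinated Z reagent, which resists β-elimination at −78 °C, and its 1,2-carbonyl addition should take place at C2 of 15, the carbonyl next to C3–OMe, because C1 is deactivated as the carbonyl of the vinylogous ester MeO–C3=C4–C1=O; the new carbinol centre is formed racemic and is lost in step 8.

Step 8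
Reactants: 18 racemic 4-[(Z)-2-ethoxyvinyl]-4-hydroxy-3-methoxy-2-[(E)-nonadec-14-enyl]cyclobut-2-en-1-one
Product: 21 5-ethoxy-2-methoxy-3-[(E)-nonadec-14-enyl]benzene-1,4-diol, via dienylketene 19 (not isolated), via cyclohexadienone 20 (not isolated)
Conditions: toluene (degassed, 0.02 M), base-washed glassware, Ar, 110 °C
Reagents that add atoms: none
Why: Heat breaks the strained bond between the ketone carbon and the carbinol carbon of 18 in a conrotatory 4π electrocyclic opening to dienylketene 19, the ketene carbon then bonds to the ethoxy-bearing vinyl terminus to give cyclohexadienone 20, and enolisation of 20 should deliver the aromatic hydroquinone 21. This is the Moore-type thermal ring expansion of 4-alkenyl-4-hydroxycyclobutenones, applied here to an alkenyl group that carries a β-alkoxy substituent. The one new ring, the six-membered carbocycle, closes by a thermal disrotatory 6π electrocyclisation that forms the bond between quinone carbons C4 and C5. The step needs torquoselectivity, and the hydroxyl group as the stronger donor should rotate outward so that the ethoxyvinyl group turns inward beside the ketene, while ketene of the other geometry mostly reverts to 18. No lasting stereocentre arises, since the carbinol centre of 18 is destroyed and the C–OEt centre of 20 vanishes on aromatisation, and the ring order alkyl, OMe, OH, H, OEt, OH is fixed by the connectivity of 18. The neutral aprotic medium should keep ionisation of the carbinol and loss of ethanol from 20 slower than enolisation, and it contains nothing that attacks the remote E alkene.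

Step 9
Reactants: 21 5-ethoxy-2-methoxy-3-[(E)-nonadec-14-enyl]benzene-1,4-diol
Product: 22 5-ethoxy-2-methoxy-3-[(E)-nonadec-14-enyl]cyclohexa-2,5-diene-1,4-dione
Conditions: Ag2O, K2CO3, Et2O, rt
Reagents that add atoms: none
Why: Hydroquinone-to-quinone oxidation with Ag2O under neutral anhydrous conditions, routine after such ring expansions and harmless to the alkoxy groups and the isolated alkene.

Step 10
Reactants: 22 5-ethoxy-2-methoxy-3-[(E)-nonadec-14-enyl]cyclohexa-2,5-diene-1,4-dione
Product: 24 2,5-dihydroxy-3-[(E)-nonadec-14-enyl]cyclohexa-2,5-diene-1,4-dione, via disodium quinonediolate 23 (not isolated)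
Conditions: 2 M aq NaOH, EtOH, 70 °C, N2; then 2 M HCl, 0 °C
Reagents that add atoms: sodium hydroxide, [Na+].[OH-]
Why: Addition–elimination of hydroxide at C2 and C5 of the two vinylogous esters (saponification of a 2,5-dialkoxybenzoquinone) gives the resonance-stabilised dianion 23, which resists further attack, and acidification should release 24 with the E alkene unchanged.

Compound list
1 | racemic hept-1-en-3-ol | CCCCC(O)C=C | starting material
2 | triethyl orthoacetate | CC(OCC)(OCC)OCC | starting material
3 | racemic 3-[(1-ethoxyethenyl)oxy]hept-1-ene (mixed ketene acetal) | CCCCC(C=C)OC(=C)OCC | intermediate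
4 | ethyl (E)-non-4-enoate | CCCC/C=C/CCC(=O)OCC | intermediate
5 | (E)-non-4-en-1-ol | CCCC/C=C/CCCO | intermediate
6 | (E)-1-bromonon-4-ene | CCCC/C=C/CCCBr | intermediate
7 | 10-bromodecan-1-ol | OCCCCCCCCCCBr | starting material
8 | (E)-non-4-enylmagnesium bromide | CCCC/C=C/CCC[Mg]Br | intermediate
9 | chloromagnesium 10-bromodecan-1-olate | Cl[Mg]OCCCCCCCCCCBr | intermediate
10 | (E)-nonadec-14-en-1-ol | CCCC/C=C/CCCCCCCCCCCCCO | intermediate
11 | (E)-19-bromononadec-5-ene | CCCC/C=C/CCCCCCCCCCCCCBr | intermediate
12 | dimethyl squarate (3,4-dimethoxycyclobut-3-ene-1,2-dione) | COC1=C(OC)C(=O)C1=O | starting material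
13 | (E)-nonadec-14-enylmagnesium bromide | CCCC/C=C/CCCCCCCCCCCCC[Mg]Br | intermediate
14 | racemic 4-hydroxy-2,3-dimethoxy-4-[(E)-nonadec-14-enyl]cyclobut-2-en-1-one | CCCC/C=C/CCCCCCCCCCCCCC1(O)C(OC)=C(OC)C1=O | intermediate
15 | 3-methoxy-4-[(E)-nonadec-14-enyl]cyclobut-3-ene-1,2-dione | CCCC/C=C/CCCCCCCCCCCCCC1=C(OC)C(=O)C1=O | intermediate
16 | (Z)-1-bromo-2-ethoxyethene | CCO/C=C\Br | starting material
17 | (Z)-2-ethoxyvinyllithium | [Li]/C=C\OCC | intermediate
18 | racemic 4-[(Z)-2-ethoxyvinyl]-4-hydroxy-3-methoxy-2-[(E)-nonadec-14-enyl]cyclobut-2-en-1-one | CCCC/C=C/CCCCCCCCCCCCCC1=C(OC)C(O)(/C=C\OCC)C1=O | intermediate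
19 | (3Z,5Z)-6-ethoxy-4-hydroxy-3-methoxy-2-[(E)-nonadec-14-enyl]hexa-1,3,5-trien-1-one (dienylketene) | CCCC/C=C/CCCCCCCCCCCCCC(=C=O)/C(OC)=C(O)\C=C/OCC | intermediate
20 | racemic 6-ethoxy-4-hydroxy-3-methoxy-2-[(E)-nonadec-14-enyl]cyclohexa-2,4-dien-1-one | CCCC/C=C/CCCCCCCCCCCCCC1=C(OC)C(O)=CC(OCC)C1=O | intermediate
21 | 5-ethoxy-2-methoxy-3-[(E)-nonadec-14-enyl]benzene-1,4-diol | CCCC/C=C/CCCCCCCCCCCCCc1c(OC)c(O)cc(OCC)c1O | intermediate
22 | 5-ethoxy-2-methoxy-3-[(E)-nonadec-14-enyl]cyclohexa-2,5-diene-1,4-dione | CCCC/C=C/CCCCCCCCCCCCCC1=C(OC)C(=O)C=C(OCC)C1=O | intermediate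
23 | disodium salt of 2,5-dihydroxy-3-[(E)-nonadec-14-enyl]cyclohexa-2,5-diene-1,4-dione | CCCC/C=C/CCCCCCCCCCCCCC1=C([O-])C(=O)C=C([O-])C1=O.[Na+].[Na+] | intermediate
24 | 2,5-dihydroxy-3-[(E)-nonadec-14-enyl]cyclohexa-2,5-diene-1,4-dione | CCCC/C=C/CCCCCCCCCCCCCC1=C(O)C(=O)C=C(O)C1=O | target

Total step count: 10. Longest linear sequence: 10 steps (1 to 24); compounds 2, 7, 12 and 16 are bought and enter directly.

Steps most likely to fail

1. Step 8.
- What may go wrong: the closure may be slowed because the Z-ethoxy group points into the forming ring and the ethoxy-bearing carbon is the less nucleophilic end of the enol ether. Reversion, capture of the ketene by the hydroxyl group, or acid-triggered dehydration of the carbinol could then take over. Ethanol could also be lost from the cyclohexadienone before it enolises.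
- Fallback: the ring expansion is run with an unsubstituted vinyl group and the C5 oxygen is introduced afterwards. It sets out from 15.
- Vinylmagnesium bromide (THF, −78 °C) should add to the same carbonyl to give racemic 4-ethenyl-4-hydroxy-3-methoxy-2-[(E)-nonadec-14-enyl]cyclobut-2-en-1-one F1.
- Heating F1 in toluene should give 2-methoxy-3-[(E)-nonadec-14-enyl]benzene-1,4-diol F2, and Ag2O should oxidise it to 2-methoxy-3-[(E)-nonadec-14-enyl]cyclohexa-2,5-diene-1,4-dione F3.
- Excess aqueous methylamine in ethanol under air should add at C5, the β-carbon of the carbonyl that the methoxy group does not deactivate, with re-oxidation. It should also displace the methoxy group, giving 2,5-bis(methylamino)-3-[(E)-nonadec-14-enyl]cyclohexa-2,5-diene-1,4-dione F4.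
- Hydrolysis of both vinylogous amides with hot aqueous NaOH in ethanol and acidification comes back to the route at 24.

2. Step 7.
- What may go wrong: the lithium reagent may decompose by β-elimination of lithium ethoxide if the exchange mixture warms. The adduct may also ionise at the carbinol carbon, with loss of water, during work-up or on silica.
- Fallback: an Arens–van Dorp-type sequence that sets out from 15.
- Lithium ethoxyacetylide F5 (ethoxyacetylene, n-BuLi, THF, −78 °C), which cannot β-eliminate, should add to the same carbonyl to give racemic 4-(ethoxyethynyl)-4-hydroxy-3-methoxy-2-[(E)-nonadec-14-enyl]cyclobut-2-en-1-one F6.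
- F6 is kept at or below room temperature, so that it does not ring-expand as the alkyne, and is semi-hydrogenated (H2, Lindlar catalyst, quinoline, EtOAc). Syn addition should give the Z enol ether, which returns to the route at 18.
- The disubstituted E alkene and the tetrasubstituted ring alkene should not be reduced under these conditions.

3. Step 6.
- What may go wrong: Wurtz dimerisation during formation of the long-chain Grignard reagent, its precipitation at −78 °C, or hydride transfer instead of addition may erode the chain-to-ring bond formation.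
- Fallback: the polarity is reversed and the chain is used as the electrophile. It sets out from 11 and gives up the ring expansion.
- Commercial 1,2,4,5-tetramethoxybenzene is lithiated (n-BuLi, TMEDA, THF, 0 °C) to 2,3,5,6-tetramethoxyphenyllithium F7.
- F7 should be alkylated by 11 (THF/DMPU) to give 1,2,4,5-tetramethoxy-3-[(E)-nonadec-14-enyl]benzene F8.
- Oxidative demethylation with ceric ammonium nitrate (MeCN/H2O, 0 °C) should give 2,5-dimethoxy-3-[(E)-nonadec-14-enyl]cyclohexa-2,5-diene-1,4-dione F9.
- Hydrolysis under the conditions of step 10 comes back to the route at 24.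

Further compounds
F1 | step 8 | racemic 4-ethenyl-4-hydroxy-3-methoxy-2-[(E)-nonadec-14-enyl]cyclobut-2-en-1-one | CCCC/C=C/CCCCCCCCCCCCCC1=C(OC)C(O)(C=C)C1=O
F2 | step 8 | 2-methoxy-3-[(E)-nonadec-14-enyl]benzene-1,4-diol | CCCC/C=C/CCCCCCCCCCCCCc1c(OC)c(O)ccc1O
F3 | step 8 | 2-methoxy-3-[(E)-nonadec-14-enyl]cyclohexa-2,5-diene-1,4-dione | CCCC/C=C/CCCCCCCCCCCCCC1=C(OC)C(=O)C=CC1=O
F4 | step 8 | 2,5-bis(methylamino)-3-[(E)-nonadec-14-enyl]cyclohexa-2,5-diene-1,4-dione | CCCC/C=C/CCCCCCCCCCCCCC1=C(NC)C(=O)C=C(NC)C1=O
F5 | step 7 | lithium ethoxyacetylide | CCOC#C[Li]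
F6 | step 7 | racemic 4-(ethoxyethynyl)-4-hydroxy-3-methoxy-2-[(E)-nonadec-14-enyl]cyclobut-2-en-1-one | CCCC/C=C/CCCCCCCCCCCCCC1=C(OC)C(O)(C#COCC)C1=O
F7 | step 6 | 2,3,5,6-tetramethoxyphenyllithium | [Li]c1c(OC)c(OC)cc(OC)c1OC
F8 | step 6 | 1,2,4,5-tetramethoxy-3-[(E)-nonadec-14-enyl]benzene | CCCC/C=C/CCCCCCCCCCCCCc1c(OC)c(OC)cc(OC)c1OC
F9 | step 6 | 2,5-dimethoxy-3-[(E)-nonadec-14-enyl]cyclohexa-2,5-diene-1,4-dione | CCCC/C=C/CCCCCCCCCCCCCC1=C(OC)C(=O)C=C(OC)C1=O
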